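## Analysis of the target

The target is a naphthazarin (5,8-dihydroxy-1,4-naphthoquinone; quinone ring C1–C4/C4a/C8a, benzenoid ring C4a–C8a) whose C2 carries C1' of a cyclobutane (C1'–C4'). C1' is the only stereocentre: it is fully substituted and (R), bonded to the angelate oxygen, to quinone C2, to the ring methylene C4' and to the quaternary C2' with its two methyl groups, and since no second centre can relay or correct it, it has to be set absolutely and never ionised afterwards. The sensitive groups are the (Z)-2-methylbut-2-enoate, which drifts to the E geometry under nucleophilic acyl catalysis, via acylium ions or by γ-deprotonation, the hindered tertiary ester on a strained ring, and the naphthazarin, which is redox-active, chelating and base-sensitive. The two rings of the naphthazarin exchange roles by tautomerism, so the drawn tautomer and the one with the side chain on the benzenoid ring are one compound. Three things make the synthesis hard: esterifying a tertiary cyclobutanol flanked by a quaternary carbon without losing the Z geometry, setting a lone quaternary carbinol between CMe2 and CH2, and unmasking the peri-phenols at the end beside that ester. One electronic fact orders the late steps: a cation at C1' is benzylic and accessible when C1' sits on an electron-rich naphthalene, but strongly disfavoured when it sits on the quinone. The strategy rests on the ring-fusion carbons C4a and C8a, each of which stands next to an oxygen-bearing carbon (C5 and C8) and is bonded to C4 and C1 respectively. The bonds C4–C4a and C1–C8a are exactly those a 3,6-dioxygenated benzyne forms with the 2- and 5-positions of a furan, whose ring oxygen then becomes one of the quinone oxygens.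

## Retrosynthetic reasoning

**18 to 17.** The two aryl O–CH3 bonds are cut last. The free naphthazarin would interfere with every earlier step (acidic, chelating, easily reduced), and methyl ethers are what the aryne partner brings. The forward cleavage is helped by the peri carbonyls and must leave the tertiary angelate alone. That is plausible only because C1' is by then attached to the electron-poor quinone ring.

**17 to 14 and 16.** The acyl C–O bond of the ester is cut, giving tertiary alcohol 14 and angelic anhydride 16 (made from two molecules of acid 15). The ester is introduced at the quinone stage and not earlier, because earlier it would meet the strong amide base of the aryne step (γ-deprotonation) or sit as a tertiary benzylic ester on an electron-rich naphthol during acid treatment. The forward step has to acylate a hindered tertiary alcohol under conditions that neither isomerise the alkene nor attack the quinone.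

**14 to 13.** The O–Si bond is cut. The silyl ether keeps the tertiary oxygen inert to strong base in the aryne step and is a poor leaving group under the acid of the bridge opening.

**13 to 10 (through 11 and 12).** The second quinone oxygen is removed and the C–O–C bridge restored. This oxygen is the only heteroatom the cycloaddition does not supply. It is added by para-oxidation of the naphthols 11 and 12 formed when the oxygen bridge of 10 opens. Either bridge C–O bond may break, because both naphthols lead to the same quinone 13, so no regiocontrol is asked of the opening.

**10 to 6 and 7 (through 8 and 9).** C1–C8a and C4–C4a are cut. This is the key disconnection: it divides the skeleton into a cheap symmetric arene and a small chiral furan that already holds the stereocentre. Because aryne 9 is symmetric there is no regiochemical question. Cutting C2–C1' instead would require adding a hindered, ortho-disubstituted naphthyl nucleophile to a ketone with no handle for enantiocontrol.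

**6 to 5, and 5 to 1 and 2 (through 3 and 4).** After removal of the silyl group, the C1'–C(furyl) bond is cut to 3-bromofuran 1 and ketone 2. The two flanks of the carbonyl in 2 (CMe2 against CH2) differ as much as two alkyl groups can, which is the best case for a catalyst-controlled addition to a dialkyl ketone. The forward reaction must deliver the furyl group to the Si face.

## Alternatives that were turned down

**Alternative 1: ketene–alkene [2+2], then enolate oxygenation.**
- Disconnection: C1'–C2' and C3'–C4', with the C1'–O bond added afterwards.
- Forward key step: the ketene released from (1,4,5,8-tetramethoxynaphthalen-2-yl)acetyl chloride A1 by Et3N, activated by EtAlCl2, adds to 2-methylpropene A2 to give cyclobutanone A3.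
- For: the ring is made from feedstock chemicals, and ketene polarity places the gem-dimethyl carbon next to the aryl-bearing carbon without fail. On this point it is stronger than the chosen route, which buys the ring as ketone 2.
- Against: A3 carries its carbonyl at C4' and is racemic at C1'. The stereocentre must then come from an enantioselective hydroxylation of a fully substituted, very hindered enolate to ketol A4. The C4' carbonyl must afterwards be removed from A4, an α-hydroxycyclobutanone prone to α-ketol rearrangement and ring contraction. The Lewis acid also meets an electron-rich tetramethoxynaphthalene. The endgame needs an oxidative demethylation that gives two regioisomeric quinones and a final demethylation.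
- Comparison: at least four more steps, and the stereocentre depends on a reagent-controlled oxygenation with little to guide it. The chosen route sets C1' in the first step by carbonyl addition and never returns to the ring.

**Alternative 2: cyclobutene by sulfur dioxide extrusion.**
- Disconnection: C3'–C4', formed as a double bond by ring contraction.
- Forward key step: the enantiopure sulfolane A5 is halogenated at an α-carbon under Ramberg–Bäcklund conditions (KOH on Al2O3 with CBr2F2 as the halogen source), closes to the episulfone and loses SO2 to give cyclobutene A6.
- For: the four-membered ring comes from an easily assembled five-membered one, and the contraction does not touch C1'.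
- Against: in A5 the silyloxy group sits on the carbon next to one of the two sulfone α-carbons. The contraction needs a carbanion at both α-carbons in turn (one for halogenation, the other for ring closure), so the carbanion beside the silyloxy carbon cannot be avoided and can expel silyloxide (E1cB). Contraction to a strained cyclobutene is the least favourable case of this reaction. A6 still needs hydrogenation, desilylation, acylation and the two-stage unmasking of the tetramethoxynaphthalene. The stereocentre must still be set by adding a hindered naphthyl nucleophile to a ketone.
- Comparison: longer by several steps and no stronger on stereocontrol. Its one advantage is independence from ketone 2. The chosen route offers a key step with no base-labile leaving group β to a carbanion.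

**Alternative 3: cyclopropylcarbinyl to cyclobutyl expansion with capture by the acid.**
- Disconnection: C2'–C3' and C1'–O.
- Forward key step: protonation of the isopropenyl group of A7 gives a tertiary cation, a cyclopropane methylene migrates, and the resulting 1-arylcyclobutyl cation is captured by angelic acid 15 to give ester A8.
- For: it is the shortest route on paper and forms the hindered tertiary ester bond directly. On this point it is clearly stronger than the chosen route, whose acylation of 14 is its weakest functional-group step.
- Against: C1' passes through a planar benzylic cation, so its configuration depends on enantioselective capture of an achiral tertiary cation by a weak nucleophile, for which there is no reliable basis. The same cation can re-form from A8 on the electron-rich ring and erase whatever selectivity is reached. Acid strong enough to protonate the alkene of A7 also isomerises the Z alkene of 15 to the E geometry. Elimination or capture before migration can compete. The tetramethoxynaphthalene endgame remains.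
- Comparison: step economy favours this alternative. The chosen route offers in its place a stereocentre fixed by a catalyst-controlled carbonyl addition and kept out of ionising conditions while it sits on an electron-rich ring.

Key step: step 3

## Route

Assumption: the sense of induction of the chiral ligand with this cyclic dialkyl ketone is not presumed. The ligand antipode that delivers the furyl group to the Si face of 2 is selected once the configuration of 5 has been assigned. Ketone 2 is taken as purchasable.

Step 1
Reactants: 1 3-bromofuran; 2 2,2-dimethylcyclobutan-1-one
Product: 5 (1R)-1-(furan-3-yl)-2,2-dimethylcyclobutan-1-ol, via furan-3-yllithium 3 (not isolated), via ethyl(furan-3-yl)zinc 4 (not isolated)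
Conditions: nBuLi, tBuOMe, −78 °C; EtZnCl (from ZnEt2, ZnCl2), −78 to 0 °C; TEEDA (N,N,N',N'-tetraethylethylenediamine), toluene; then 2, Ti(OiPr)4, trans-1,2-bis(2-exo-hydroxycamphor-10-sulfonamido)cyclohexane ligand (10 mol%), rt; H2O
Reagents that add atoms: none
Why: Catalytic enantioselective addition of a heteroarylzinc reagent to a ketone under Ti(OiPr)4 with a chiral bis(sulfonamide) diol ligand; the mixed ethyl(heteroaryl)zinc transfers its sp2 group, the diamine binds LiCl that would drive a racemic background addition, and the catalyst distinguishes the CMe2 flank from the CH2 flank so that Si-face delivery gives the (R)-carbinol. The lithio-furan is kept at −78 °C until transmetalated so that it does not migrate to the 2-position.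

Step 2
Reactants: 5 (1R)-1-(furan-3-yl)-2,2-dimethylcyclobutan-1-ol
Product: 6 3-[(1R)-2,2-dimethyl-1-(triethylsilyloxy)cyclobutyl]furan
Conditions: Et3SiOTf, 2,6-lutidine, CH2Cl2, −78 to 0 °C
Reagents that add atoms: triethylsilyl trifluoromethanesulfonate, CC[Si](CC)(CC)OS(=O)(=O)C(F)(F)F
Why: Silylation of a hindered tertiary alcohol with a silyl triflate and a hindered pyridine base; the buffered medium protects the acid-sensitive furyl carbinol and C1' is not involved.

Step 3
Reactants: 6 3-[(1R)-2,2-dimethyl-1-(triethylsilyloxy)cyclobutyl]furan; 7 2-bromo-1,4-dimethoxybenzene
Product: 10 2-[(1R)-2,2-dimethyl-1-(triethylsilyloxy)cyclobutyl]-5,8-dimethoxy-1,4-dihydro-1,4-epoxynaphthalene (both bridgehead diastereomers), via (2-bromo-3,6-dimethoxyphenyl)lithium 8 (not isolated), via 3,6-dimethoxybenzyne 9 (not isolated)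
Conditions: 7 (3 equiv), LiTMP (lithium 2,2,6,6-tetramethylpiperidide, from TMPH and nBuLi), THF, −78 °C; then 6 (1 equiv), −78 °C to rt
Reagents that add atoms: none
Why: The amide removes the ring hydrogen of 7 that lies between bromine and methoxy to give aryllithium 8, which persists at −78 °C and loses LiBr on warming to the symmetric aryne 9; furan 6 is added only after the amide is consumed, so it meets the free amine and 9 but no strong base. Aryne 9 then adds across C2 and C5 of the furan in a concerted suprafacial [4+2] cycloaddition, the established reaction of 3,6-dimethoxybenzyne with furans to give 1,4-epoxy-1,4-dihydronaphthalenes. The new six-membered carbocycle closes by two-bond annulation (C1–C8a and C4–C4a formed together), which also creates the oxygen-bridged bicycle, so no single-bond cyclisation mode applies. The bridgehead centres C1 and C4 are formed without control because the remote carbinol cannot bias the faces of the planar furan; both diastereomers are carried on since these centres vanish on aromatisation. No regioselectivity is required: both aryne carbons have the same methoxy neighbour, so either orientation gives one constitution. The step needs chemoselectivity for cycloaddition over addition of the amine or of 8 to the aryne, which rests on the electron-rich diene, the bulk of the amine and the excess of 7. C1' keeps its configuration because no bond to it is made or broken.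

Step 4
Reactants: 10 2-[(1R)-2,2-dimethyl-1-(triethylsilyloxy)cyclobutyl]-5,8-dimethoxy-1,4-dihydro-1,4-epoxynaphthalene
Product: 13 2-[(1R)-2,2-dimethyl-1-(triethylsilyloxy)cyclobutyl]-5,8-dimethoxynaphthalene-1,4-dione, via 2-substituted 1-naphthol 11 (not isolated), via 3-substituted 1-naphthol 12 (not isolated)
Conditions: TFA (cat.), CH2Cl2, 0 °C; then K2NO(SO3)2, aq. KH2PO4, Bu4NHSO4 (cat.), CH2Cl2/H2O, rt
Reagents that add atoms: potassium nitrosodisulfonate, [K+].[K+].[O]N(S(=O)(=O)[O-])S(=O)(=O)[O-]
Why: Acid-catalysed isomerisation of a 1,4-epoxy-1,4-dihydronaphthalene to a 1-naphthol (ionisation of a bridge C–O bond assisted by the ortho methoxy group, then hydride shift and enolisation), followed by Teuber oxidation of the air-sensitive naphthols at the free para position; both regioisomeric naphthols give the same 1,4-quinone. The silyl ether is a poor leaving group under catalytic anhydrous acid, so C1' should not ionise.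

Step 5
Reactants: 13 2-[(1R)-2,2-dimethyl-1-(triethylsilyloxy)cyclobutyl]-5,8-dimethoxynaphthalene-1,4-dione
Product: 14 2-[(1R)-1-hydroxy-2,2-dimethylcyclobutyl]-5,8-dimethoxynaphthalene-1,4-dione
Conditions: HF·pyridine, pyridine, THF, 0 °C to rt
Reagents that add atoms: none
Why: Fluoride-driven Si–O cleavage under buffered, weakly acidic conditions that a quinone tolerates where basic fluoride would not; C1' now sits on the electron-poor ring and cannot ionise.

Step 6
Reactants: 15 angelic acid [(2Z)-2-methylbut-2-enoic acid] (2 equiv)
Product: 16 angelic anhydride [(2Z)-2-methylbut-2-enoic anhydride]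
Conditions: DCC (0.5 equiv relative to 15), CH2Cl2, 0 °C to rt; filter off the urea
Reagents that add atoms: angelic acid (the second molecule of 15), C/C=C(/C)C(=O)O
Why: Carbodiimide dehydration: one molecule of acid adds to DCC to give the O-acylisourea, and a second molecule of the same acid attacks it to give the symmetric anhydride and N,N'-dicyclohexylurea. The reaction runs at low temperature without a nucleophilic catalyst, so the Z geometry of both acyl groups should be kept.

Step 7
Reactants: 14 2-[(1R)-1-hydroxy-2,2-dimethylcyclobutyl]-5,8-dimethoxynaphthalene-1,4-dione; 16 angelic anhydride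
Product: 17 (1R)-1-(5,8-dimethoxy-1,4-dioxo-1,4-dihydronaphthalen-2-yl)-2,2-dimethylcyclobutyl (2Z)-2-methylbut-2-enoate
Conditions: MgBr2·OEt2, Et3N, CH2Cl2, rt, dark
Reagents that add atoms: none
Why: Dual-activation acylation of a hindered tertiary alcohol with an anhydride by MgBr2 and a tertiary amine: the magnesium alkoxide forms under mild base while the anhydride is activated by coordination. No acyl chloride, acylium ion or pyridine-type catalyst is present that would open a path to the tiglate, and no strong base meets the quinone.

Step 8
Reactants: 17 (1R)-1-(5,8-dimethoxy-1,4-dioxo-1,4-dihydronaphthalen-2-yl)-2,2-dimethylcyclobutyl (2Z)-2-methylbut-2-enoate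
Product: 18 (1R)-1-(5,8-dihydroxy-1,4-dioxo-1,4-dihydronaphthalen-2-yl)-2,2-dimethylcyclobutyl (2Z)-2-methylbut-2-enoate (CNP0326301.1)
Conditions: BCl3, CH2Cl2, −78 to −20 °C; H2O
Reagents that add atoms: none
Why: Chelation-assisted cleavage of aryl methyl ethers peri to a carbonyl: boron bridges the quinone oxygen and the methoxy oxygen and chloride removes the methyl group; both methoxy groups are peri to quinone carbonyls. The tertiary ester should survive because a cation at C1' next to the quinone is disfavoured, and the low temperature protects the Z alkene.

## Compound list

1 | 3-bromofuran | Brc1ccoc1 | starting material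
2 | 2,2-dimethylcyclobutan-1-one | CC1(C)CCC1=O | starting material
3 | furan-3-yllithium | [Li]c1ccoc1 | intermediate
4 | ethyl(furan-3-yl)zinc | CC[Zn]c1ccoc1 | intermediate
5 | (1R)-1-(furan-3-yl)-2,2-dimethylcyclobutan-1-ol | O[C@]1(c2ccoc2)CCC1(C)C | intermediate
6 | 3-[(1R)-2,2-dimethyl-1-(triethylsilyloxy)cyclobutyl]furan | CC[Si](CC)(CC)O[C@]1(c2ccoc2)CCC1(C)C | intermediate
7 | 2-bromo-1,4-dimethoxybenzene | COc1ccc(OC)c(Br)c1 | starting material
8 | (2-bromo-3,6-dimethoxyphenyl)lithium | [Li]c1c(OC)ccc(OC)c1Br | intermediate
9 | 3,6-dimethoxybenzyne | COC1=CC=C(OC)C#C1 | intermediate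
10 | 2-[(1R)-2,2-dimethyl-1-(triethylsilyloxy)cyclobutyl]-5,8-dimethoxy-1,4-dihydro-1,4-epoxynaphthalene, both bridgehead diastereomers | CC[Si](CC)(CC)O[C@]1(C2=CC3OC2c2c(OC)ccc(OC)c23)CCC1(C)C | intermediate
11 | 2-[(1R)-2,2-dimethyl-1-(triethylsilyloxy)cyclobutyl]-5,8-dimethoxynaphthalen-1-ol | CC[Si](CC)(CC)O[C@]1(c2ccc3c(OC)ccc(OC)c3c2O)CCC1(C)C | intermediate
12 | 3-[(1R)-2,2-dimethyl-1-(triethylsilyloxy)cyclobutyl]-5,8-dimethoxynaphthalen-1-ol | CC[Si](CC)(CC)O[C@]1(c2cc(O)c3c(OC)ccc(OC)c3c2)CCC1(C)C | intermediate
13 | 2-[(1R)-2,2-dimethyl-1-(triethylsilyloxy)cyclobutyl]-5,8-dimethoxynaphthalene-1,4-dione | CC[Si](CC)(CC)O[C@]1(C2=CC(=O)c3c(OC)ccc(OC)c3C2=O)CCC1(C)C | intermediate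
14 | 2-[(1R)-1-hydroxy-2,2-dimethylcyclobutyl]-5,8-dimethoxynaphthalene-1,4-dione | O[C@]1(C2=CC(=O)c3c(OC)ccc(OC)c3C2=O)CCC1(C)C | intermediate
15 | angelic acid, (2Z)-2-methylbut-2-enoic acid | C/C=C(/C)C(=O)O | starting material
16 | angelic anhydride, (2Z)-2-methylbut-2-enoic anhydride | C/C=C(/C)C(=O)OC(=O)/C(C)=C\C | intermediate
17 | (1R)-1-(5,8-dimethoxy-1,4-dioxo-1,4-dihydronaphthalen-2-yl)-2,2-dimethylcyclobutyl (2Z)-2-methylbut-2-enoate | C/C=C(/C)C(=O)O[C@]1(C2=CC(=O)c3c(OC)ccc(OC)c3C2=O)CCC1(C)C | intermediate
18 | (1R)-1-(5,8-dihydroxy-1,4-dioxo-1,4-dihydronaphthalen-2-yl)-2,2-dimethylcyclobutyl (2Z)-2-methylbut-2-enoate | C/C=C(/C)C(=O)O[C@]1(C2=CC(=O)c3c(O)ccc(O)c3C2=O)CCC1(C)C | target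

## Step count and least certain steps

Total step count: 8. Longest linear sequence: 7 steps (steps 1, 2, 3, 4, 5, 7 and 8, from 1 to 18). Step 6 is a one-step side branch.

**Step 3 (key step).** The aryne may be consumed faster by aryllithium 8 or by the amine than by the hindered 3-substituted furan, or residual amide may metalate the furan at an α-position, so that 6 is left unconverted. Fallback, setting out from 7 and 6 and returning at 10: 7 would be lithiated with LiN(iPr)2 at −78 °C and quenched with BrCCl2CCl2Br to give 2,3-dibromo-1,4-dimethoxybenzene F1. Slow addition of nBuLi to F1 and 6 in toluene would then release 9 by bromine–lithium exchange and loss of LiBr. No amide or amine is present when the aryne meets the furan, and 8 is kept at low concentration.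

**Step 7.** The tertiary hydroxyl between the quaternary C2' and the quinone may acylate too slowly, and forcing the reaction invites Z-to-E isomerisation of the acyl group. Fallback, setting out from 10 and returning at 17: the acylation is moved ahead of aromatisation, where a lithium alkoxide can be used. Bu4NF in THF would give (1R)-1-(5,8-dimethoxy-1,4-dihydro-1,4-epoxynaphthalen-2-yl)-2,2-dimethylcyclobutan-1-ol F2. Deprotonation with LiN(SiMe3)2 at −78 °C and addition of 16 would give (1R)-1-(5,8-dimethoxy-1,4-dihydro-1,4-epoxynaphthalen-2-yl)-2,2-dimethylcyclobutyl (2Z)-2-methylbut-2-enoate F3. Catalytic TFA and then K2NO(SO3)2, as in step 4, would pass through (1R)-1-(1-hydroxy-5,8-dimethoxynaphthalen-2-yl)-2,2-dimethylcyclobutyl (2Z)-2-methylbut-2-enoate F4 and (1R)-1-(4-hydroxy-5,8-dimethoxynaphthalen-2-yl)-2,2-dimethylcyclobutyl (2Z)-2-methylbut-2-enoate F5 to 17. This order is not the first choice because a tertiary ester on an electron-rich naphthol is more prone to ionisation and acyl shift than the silyl ether.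

**Step 1.** Facial discrimination may be poor or addition slow, because the substrate is a hindered dialkyl ketone and not the aryl ketone for which such catalysts work best. Fallback, setting out from 1 and 2 and returning at 5: 3 would be added to 2 in the presence of CeCl3 to give racemic 1-(furan-3-yl)-2,2-dimethylcyclobutan-1-ol F6, which would be resolved by preparative chromatography on a chiral stationary phase.

**Step 4.** Two processes threaten it. Acid may ionise the C1'–O bond while C1' is on the electron-rich ring. The naphthol whose para carbon lies next to the bulky side chain (12) may be oxidised at the ortho position instead. Fallback, setting out from 10 and returning at 13: after the acid opening the naphthols would be oxidised with PhI(OCOCF3)2 in aqueous MeCN. This replaces radical coupling with a bulky nitroxyl by capture of a phenoxenium ion by water, a small nucleophile, at C4. The fallback makes no new compound (F0).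

**Step 8.** The Lewis acid may isomerise the angelate or cleave the ester before both methyl groups are removed. Fallback, setting out from 17 and returning at 18: oxidative demethylation with AgO and HNO3 in dioxane would give (1R)-2,2-dimethyl-1-(1,4,5,8-tetraoxo-1,4,5,8-tetrahydronaphthalen-2-yl)cyclobutyl (2Z)-2-methylbut-2-enoate F7. Mild reduction with aqueous Na2S2O4 would then give the naphthazarin without any Lewis acid.

## Further compounds

F1 | step 3 | 2,3-dibromo-1,4-dimethoxybenzene | COc1ccc(OC)c(Br)c1Br
F2 | step 7 | (1R)-1-(5,8-dimethoxy-1,4-dihydro-1,4-epoxynaphthalen-2-yl)-2,2-dimethylcyclobutan-1-ol | O[C@]1(C2=CC3OC2c2c(OC)ccc(OC)c23)CCC1(C)C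
F3 | step 7 | (1R)-1-(5,8-dimethoxy-1,4-dihydro-1,4-epoxynaphthalen-2-yl)-2,2-dimethylcyclobutyl (2Z)-2-methylbut-2-enoate | C/C=C(/C)C(=O)O[C@]1(C2=CC3OC2c2c(OC)ccc(OC)c23)CCC1(C)C
F4 | step 7 | (1R)-1-(1-hydroxy-5,8-dimethoxynaphthalen-2-yl)-2,2-dimethylcyclobutyl (2Z)-2-methylbut-2-enoate | C/C=C(/C)C(=O)O[C@]1(c2ccc3c(OC)ccc(OC)c3c2O)CCC1(C)C
F5 | step 7 | (1R)-1-(4-hydroxy-5,8-dimethoxynaphthalen-2-yl)-2,2-dimethylcyclobutyl (2Z)-2-methylbut-2-enoate | C/C=C(/C)C(=O)O[C@]1(c2cc(O)c3c(OC)ccc(OC)c3c2)CCC1(C)C
F6 | step 1 | racemic 1-(furan-3-yl)-2,2-dimethylcyclobutan-1-ol | OC1(c2ccoc2)CCC1(C)C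
F0 | step 4 | none | none
F7 | step 8 | (1R)-2,2-dimethyl-1-(1,4,5,8-tetraoxo-1,4,5,8-tetrahydronaphthalen-2-yl)cyclobutyl (2Z)-2-methylbut-2-enoate | C/C=C(/C)C(=O)O[C@]1(C2=CC(=O)C3=C(C2=O)C(=O)C=CC3=O)CCC1(C)C
A1 | alternative 1 | (1,4,5,8-tetramethoxynaphthalen-2-yl)acetyl chloride | COc1ccc(OC)c2c(OC)c(CC(=O)Cl)cc(OC)c12
A2 | alternative 1 | 2-methylpropene | CC(C)=C
A3 | alternative 1 | 3,3-dimethyl-2-(1,4,5,8-tetramethoxynaphthalen-2-yl)cyclobutan-1-one, racemic | COc1ccc(OC)c2c(OC)c(C3C(=O)CC3(C)C)cc(OC)c12
A4 | alternative 1 | (2R)-2-hydroxy-3,3-dimethyl-2-(1,4,5,8-tetramethoxynaphthalen-2-yl)cyclobutan-1-one | O[C@]1(c2cc(OC)c3c(OC)ccc(OC)c3c2OC)C(=O)CC1(C)C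
A5 | alternative 2 | tert-butyl{[(3S)-4,4-dimethyl-1,1-dioxo-3-(1,4,5,8-tetramethoxynaphthalen-2-yl)thiolan-3-yl]oxy}dimethylsilane | CC(C)(C)[Si](C)(C)O[C@]1(c2cc(OC)c3c(OC)ccc(OC)c3c2OC)CS(=O)(=O)CC1(C)C
A6 | alternative 2 | tert-butyl{[(1R)-4,4-dimethyl-1-(1,4,5,8-tetramethoxynaphthalen-2-yl)cyclobut-2-en-1-yl]oxy}dimethylsilane | CC(C)(C)[Si](C)(C)O[C@]1(c2cc(OC)c3c(OC)ccc(OC)c3c2OC)C=CC1(C)C
A7 | alternative 3 | 1,4,5,8-tetramethoxy-2-[1-(prop-1-en-2-yl)cyclopropyl]naphthalene | CC(=C)C1(c2cc(OC)c3c(OC)ccc(OC)c3c2OC)CC1
A8 | alternative 3 | (1R)-2,2-dimethyl-1-(1,4,5,8-tetramethoxynaphthalen-2-yl)cyclobutyl (2Z)-2-methylbut-2-enoate | C/C=C(/C)C(=O)O[C@]1(c2cc(OC)c3c(OC)ccc(OC)c3c2OC)CCC1(C)C
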